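| flask | starting complex | incoming ligand | leaving ligand | remark | time |
|---|---|---|---|---|---|
| Friday's | 0.32 M | 0.75 equiv | 0.50 equiv | run made earlier |  |
| flask | 0.32 M | 1.50 equiv | 0.500 equiv |  | 3.0 h |

Friday's run (percent of the starting complex charged)

| time / min | isomer of the product / % | complex with one exchanged / % |
|---|---|---|
| 8.00 | 8.2 | 4.4 |
| 15.0 | 13.3 | 1.7 |
| 25.0 | 16.2 | 1.3 |
| 30.0 | 16.8 | 1.2 |
| 40.0 | 16.9 | 0.8 |
| 50.0 | 17.7 | 1.0 |

(scatter of a reading: 0.3 percentage points)

- the reaction counts as stopped when no species that holds the starting complex changes by six tenths of a point or more over the second half of the time
- no earlier run changes the charge of incoming ligand; that part of a forecast is a guess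

* which holds at 3.0 h: what has brought the reaction to rest, or that it has not come to rest (the incoming ligand has run out first / forward and back rates have come level / it is still moving / all of the starting complex has reacted)
* amount of isomer of the product at 3.0 h, in percent of the starting complex charged

I start with the easy step: Friday's rate. I add both complexes, because each holds one exchange. They reach 12.6% at 8.00 min and 18.7% at 50.0 min. I divide the first read rate by the read rate between 25.0 min and 50.0 min:

slowing = 32.8

Use of starting complex and incoming ligand, one for one, gives this factor:

depletion = 1.64

So the read slowing exceeds depletion. My guess, which the readings do not prove, is that the incoming ligand also consumes itself, second order in [incoming ligand]. I then define the crossover charge a: the ligand level, in equivalents, at which its self-loss equals its use on the starting complex. With the starting complex held near its charge, the useful share of the ligand's rate is a/(a + [incoming ligand]), and summing that as the ligand falls gives: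

exchanged = a · ln(1 + charge/a)

Friday's last reading gives a read value of a = 0.0802 equivalents. For 1.50 equiv, I reckon 23.9% exchanged, in both complexes together. My own expectation is that the incoming ligand runs out first.

The forecast differs: forward and back rates have come level, with 28% isomer, on the ground that “The plateau is therefore equilibrium”.

The flask gives: the incoming ligand has run out first, with 23.1% isomer.

    starting complex + incoming ligand → leaving ligand + complex with one exchanged (k = 0.210 M⁻¹ min⁻¹)
    complex with one exchanged ⇌ isomer of the product (K = 31.0, k = 0.240 min⁻¹)
    complex with one exchanged + incoming ligand → leaving ligand + complex with two exchanged (k = 0.140 M⁻¹ min⁻¹)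
    2 incoming ligand → homo dimer (k = 1.10 M⁻¹ min⁻¹)

In this flask the midpoint of turnover comes at 0.712 min for the step to homo dimer and at 3.13 min for the step on the starting complex, and at 0.300 h the incoming ligand stands at 2.80% of its charge. The step from complex with one exchanged to isomer has 99.7% of its turnover behind it by 1.50 h, and the incoming ligand, the limiting reagent, stands at 0% of its charge at 3.00 h. The crossover charge gave 23.9%, and the two complexes in this flask hold 23.9%. For the neighbour with 0.380 equiv, it gives 14.0%, and the same two complexes in that flask hold 14.5%.

The runs stem from a simulated flask for substances that don't exist, and the scatter is random.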